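A direct plan (ring A = p-phenylene, ring B = phenol ring, ring C = m-phenylene, ring D = quinone) would buy all four arenes. It would join them by two SNAr reactions on fluorobenzaldehydes, the second on 2-fluoro-3,6-dimethoxybenzaldehyde A1, and by a Sonogashira/hydrogenation bridge, to reach the open dialdehyde A2.
It would close the 18-membered ring by McMurry coupling to stilbene A3, hydrogenate, cleave three methyl ethers with BBr3 to the hydroquinone triol A4, and oxidise with Ag2O.
Weak point 1 would be the SNAr that makes the ring C–O–ring D ether. The fluoride of A1 would sit between CHO and OMe on a ring carrying two donor methoxy groups, so a hindered, poorly activated substitution near 130 °C would be asked of an advanced phenol-aldehyde.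
Weak point 2 would be the McMurry ring closure. Only dilution would favour the ring over pinacols and oligomers, a large excess of low-valent titanium would meet the most valuable intermediate, and the alkene formed would have to be removed again.
Weak point 3 would be the hydrogenation/BBr3/Ag2O end game. Three steps would add no skeletal complexity, A4 would be air-sensitive and carried crude, and the oxidant would have to spare the free ring B phenol.

**Plan of the new route**
Hardest feature: the doubly flanked ring C–O–C2 bond of ring D. It is a link of the 18-membered ring and also part of a sensitive aryloxyquinone that must coexist with the free ring B phenol.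
Enabling feature: in ring D (C1=O, C2–OAr, C3–CH2, C4=O, C5H=C6H) both macrocycle bonds stand on the neighbouring carbons C2/C3 between the carbonyls, and the far edge C5–C6 is a bare CH=CH. C1–C2=C3–C4 is therefore a squarate (cyclobutenedione, with an extra bond C1–C4), and C5–C6 is acetylene.
Cuts, in order: C4–C5 and C1–C6 of ring D (ring expansion of an ethynyl-hydroxycyclobutenone); O–C2 (a vinylogous ester, closed on the four-membered ring); C3–CH2 (alkyllithium + diisopropyl squarate); the B–C bridge (B-alkyl Suzuki); the A–O–B ether (SNAr).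
Ring order: A, B and C are bought, the four-membered ring comes from the squarate, the 18-membered ring follows, and ring D forms last, directly as the quinone.
The hindered SNAr becomes an acyl-type substitution at room temperature. There is no carbonyl coupling, no alkene to remove, no methyl ether, no hydroquinone and no oxidant, because the ring expansion is redox-neutral. The regiochemistry of acetylide addition does not matter, since C5 and C6 both carry H.

Key step: step 11

Assumption: the target SMILES has no stereocentre and the 18-membered ring is taken as conformationally mobile (no stable planar chirality), so the compound is achiral and no enantiocontrol is needed.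
Notation: the ring D numbering C1–C4 given above is also used for the four-membered ring.

**Step 1**
Reactants: 1 3-vinylphenol
Product: 2 1-(methoxymethoxy)-3-vinylbenzene
Conditions: MOMCl, i-Pr2NEt, CH2Cl2, 0 °C → rt
Reagents that add atoms: chloromethyl methyl ether, COCCl
Why: Base-mediated O-alkylation of the phenol with the reactive α-chloro ether (MOM protection) should be clean, and the acetal withstands borane, palladium/base, peracid and alkyllithium yet falls in the same aqueous acid that later hydrolyses the squarate ester.

**Step 2**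
Reactants: 3 tyrosol [4-(2-hydroxyethyl)phenol]; 4 4-bromo-2-fluorobenzaldehyde
Product: 5 4-bromo-2-[4-(2-hydroxyethyl)phenoxy]benzaldehyde
Conditions: K2CO3, DMF, 90 °C
Reagents that add atoms: none
Why: SNAr, in which carbonate ionises only the phenol of 3 and the phenoxide displaces the fluoride activated by the ortho formyl group and flanked on one side only, whereas bromide is a far poorer leaving group in addition–elimination and the alkanol stays neutral.

**Step 3**
Reactants: 2 1-(methoxymethoxy)-3-vinylbenzene; 5 4-bromo-2-[4-(2-hydroxyethyl)phenoxy]benzaldehyde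
Product: 7 2-[4-(2-hydroxyethyl)phenoxy]-4-{2-[3-(methoxymethoxy)phenyl]ethyl}benzaldehyde, via B-{2-[3-(methoxymethoxy)phenyl]ethyl}-9-borabicyclo[3.3.1]nonane 6 (not isolated)
Conditions: 2 (1.3 equiv), 9-BBN (1.2 equiv), THF, rt; then 5, PdCl2(dppf) (5 mol%), aq K3PO4, DMF/THF, 50 °C
Reagents that add atoms: none
Why: Anti-Markovnikov hydroboration of the styrene followed by B-alkyl Suzuki–Miyaura coupling installs the saturated B–C bridge in one operation at the C–Br bond activated by the para formyl group; the slight excess of 2 over 9-BBN leaves no B–H to reduce the aldehyde, and the free alkanol is tolerated.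

**Step 4**
Reactants: 7 2-[4-(2-hydroxyethyl)phenoxy]-4-{2-[3-(methoxymethoxy)phenyl]ethyl}benzaldehyde
Product: 9 2-[4-(2-hydroxyethyl)phenoxy]-4-{2-[3-(methoxymethoxy)phenyl]ethyl}phenol, via 2-[4-(2-hydroxyethyl)phenoxy]-4-{2-[3-(methoxymethoxy)phenyl]ethyl}phenyl formate 8 (not isolated)
Conditions: mCPBA, CH2Cl2, rt; then K2CO3 (cat.), MeOH, rt
Reagents that add atoms: 3-chloroperoxybenzoic acid, OOC(=O)c1cccc(Cl)c1
Why: Baeyer–Villiger (Dakin-type) oxidation, in which the electron-rich aryl group (ortho aryloxy, para alkyl) migrates in preference to hydrogen, followed by methanolysis of formate 8, turns the group that activated the SNAr into the ring B hydroxyl at exactly the required position.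

**Step 5**
Reactants: 9 2-[4-(2-hydroxyethyl)phenoxy]-4-{2-[3-(methoxymethoxy)phenyl]ethyl}phenol
Product: 10 2-[4-(2-iodoethyl)phenoxy]-4-{2-[3-(methoxymethoxy)phenyl]ethyl}phenol
Conditions: PPh3, I2, imidazole, CH2Cl2, 0 °C → rt
Reagents that add atoms: iodine, II
Why: Appel-type iodination (Garegg–Samuelsson conditions) converts only the primary alkanol, since an aryloxyphosphonium ion cannot undergo SN2 displacement, and imidazole keeps the medium neutral for the MOM acetal.

**Step 6**
Reactants: 10 2-[4-(2-iodoethyl)phenoxy]-4-{2-[3-(methoxymethoxy)phenyl]ethyl}phenol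
Product: 11 {2-[4-(2-iodoethyl)phenoxy]-4-{2-[3-(methoxymethoxy)phenyl]ethyl}phenoxy}triisopropylsilane
Conditions: TIPSCl, imidazole, DMAP (cat.), CH2Cl2, rt
Reagents that add atoms: chlorotriisopropylsilane, CC(C)[Si](Cl)(C(C)C)C(C)C
Why: Imidazole-mediated silylation of the only remaining OH gives a phenolic TIPS ether, further shielded by the ortho aryloxy group, that should survive alkyllithium at −78 °C and warm aqueous acid and still leave with fluoride at the end.

**Step 7**
Reactants: 11 the TIPS-protected iodide; 12 diisopropyl squarate (3,4-diisopropoxycyclobut-3-ene-1,2-dione)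
Product: 16 3-isopropoxy-4-[2-(4-{5-[2-(3-(methoxymethoxy)phenyl)ethyl]-2-(triisopropylsilyloxy)phenoxy}phenyl)ethyl]cyclobut-3-ene-1,2-dione, via arylethyllithium 13 (not isolated), via lithium alkoxide 14 (not isolated), via trifluoroacetate 15 (not isolated)
Conditions: t-BuLi (2.1 equiv), Et2O/pentane, −78 °C; 12, THF, −78 °C; (CF3CO)2O, −78 °C; H2O, → rt
Reagents that add atoms: water, O
Why: Lithium–iodine exchange of the primary iodide with two equivalents of t-BuLi gives 13 faster than any ortho-lithiation at −78 °C, 13 adds 1,2 to a squarate carbonyl to give racemic 14, and trifluoroacetylation to racemic 15 followed by ionisation and hydrolysis of the resulting oxocarbenium ion is the standard non-acidic route to 3-alkyl-4-alkoxycyclobutenediones, so the MOM group is kept.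

**Step 8**
Reactants: 16 the 3-isopropoxy-4-alkylcyclobutenedione
Product: 17 3-hydroxy-4-[2-(4-{5-[2-(3-hydroxyphenyl)ethyl]-2-(triisopropylsilyloxy)phenoxy}phenyl)ethyl]cyclobut-3-ene-1,2-dione (semisquaric acid; ring C phenol free)
Conditions: 6 M HCl, THF, 50 °C
Reagents that add atoms: water, O
Why: Aqueous acid hydrolyses the vinylogous isopropyl ester to the semisquaric acid and the MOM acetal to the ring C phenol in one operation, while phenolic TIPS ethers are particularly slow to cleave under acidic conditions.

**Step 9**
Reactants: 17 the semisquaric acid with free ring C phenol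
Product: 19 macrocyclic cyclobutenedione (18-membered ring; C2 of the cyclobut-3-ene-1,2-dione O-linked to ring C; C3 bearing the CH2CH2–ring A bridge; OTIPS on ring B), via chlorocyclobutenedione 18 (not isolated)
Conditions: (COCl)2 (1.1 equiv), DMF (cat.), CH2Cl2, 0 °C → rt, evaporate; then syringe-pump addition to i-Pr2NEt, DMAP (cat.), CH2Cl2 (1 mM final), rt
Reagents that add atoms: none
Why: Base-free Vilsmeier-type chlorination picks the strongly acidic semisquaric OH (a vinylogous carboxylic acid) over the neutral phenol to give the 3-chloro-4-alkylcyclobutenedione 18, and slow addition of 18 to base then closes the 18-membered ring by addition–elimination of the ring C phenol at C2 (a vinylogous macrolactonisation via the acid chloride), which should be fast at room temperature because the external angles of about 135° at the four-membered ring hold both neighbours of C2 back and the only other phenol is silylated.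

**Step 10**
Reactants: 19 the macrocyclic cyclobutenedione; 20 acetylene
Product: 22 macrocyclic 4-ethynyl-4-hydroxycyclobut-2-enone (racemic; C1 carbinol carbon bearing OH plus C≡CH; C2 bearing O–ring C; C3 bearing the CH2CH2 bridge; C4 ketone), via lithium acetylide 21 (not isolated)
Conditions: 20 (excess), n-BuLi, THF, −78 °C; then 19, −78 °C; aq NH4Cl at −78 °C
Reagents that add atoms: none
Why: 1,2-Addition of an alkynyllithium to a cyclobutenedione is expected at C1, the carbonyl not deactivated by vinylogous-ester resonance, acetylides being the carbon nucleophiles least prone to conjugate addition; the new carbinol centre is racemic and is erased in step 11, and addition at C4 would lead to the same quinone.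

**Step 11**
Reactants: 22 the macrocyclic 4-ethynyl-4-hydroxycyclobutenone
Product: 24 O-triisopropylsilyl-marchantinquinone (ring B OH of the target replaced by OTIPS), via macrocyclic (Z)-enynylketene 23 (not isolated)
Conditions: toluene (5 mM, degassed), 110 °C
Reagents that add atoms: none
Why: Heating cleaves the C1–C4 bond of the cyclobutenone by conrotatory 4π electrocyclic ring opening, in which the donor hydroxyl on C1 rotates outward (torquoselectivity) and thereby turns the ethynyl group inward, cis to the ketene, in (Z)-enynylketene 23. The ketene carbon C4 then bonds to the terminal alkyne carbon C5 (Moore cyclisation, the ketene counterpart of the Myers–Saito reaction) to give a six-membered σ-aryl/phenoxyl diradical, and shift of the hydroxyl hydrogen to C6 delivers the quinone with no oxidant. The closest known reaction type is the thermal rearrangement of 4-alkynyl-4-hydroxy-3-alkoxy-2-alkylcyclobutenones to 2-alkoxy-3-alkyl-1,4-benzoquinones. Ring D is the only ring closed, by 6-endo-dig attack at the alkyne, while the 18-membered ring persists because C2 and C3 stay bonded throughout, and the release of four-ring strain together with quinone formation pays for the narrowing of the external angles at C2/C3 that tightens the macrocycle. The selectivity needed is six- over five-membered closure, which the terminal alkyne secures because it offers no radical-stabilising substituent at C5, and the σ-radical at C6 lies para to the C3 side chain and meta to the C2 aryloxy group, pointing away from the macrocycle, so it cannot reach the benzylic hydrogens. No stereocentre is formed, the racemic carbinol centre disappears, and both regioisomers of 22 converge on 24 because C5 and C6 both carry hydrogen.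

**Step 12**
Reactants: 24 O-triisopropylsilyl-marchantinquinone
Product: 25 marchantinquinone
Conditions: HF·pyridine, THF, 0 °C → rt
Reagents that add atoms: none
Why: Fluoride-induced cleavage of the phenolic silyl ether in an acidic, weakly nucleophilic medium avoids a free phenoxide next to the electrophilic aryloxyquinone, and quinones tolerate HF·pyridine.

**Compound list**
1 | 3-vinylphenol | C=Cc1cccc(O)c1 | starting material
2 | 1-(methoxymethoxy)-3-vinylbenzene | C=Cc1cccc(OCOC)c1 | intermediate
3 | tyrosol, 4-(2-hydroxyethyl)phenol | OCCc1ccc(O)cc1 | starting material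
4 | 4-bromo-2-fluorobenzaldehyde | O=Cc1ccc(Br)cc1F | starting material
5 | 4-bromo-2-[4-(2-hydroxyethyl)phenoxy]benzaldehyde | O=Cc1ccc(Br)cc1Oc1ccc(CCO)cc1 | intermediate
6 | B-{2-[3-(methoxymethoxy)phenyl]ethyl}-9-borabicyclo[3.3.1]nonane | COCOc1cccc(CCB2C3CCCC2CCC3)c1 | intermediate
7 | 2-[4-(2-hydroxyethyl)phenoxy]-4-{2-[3-(methoxymethoxy)phenyl]ethyl}benzaldehyde | O=Cc1ccc(CCc2cccc(OCOC)c2)cc1Oc1ccc(CCO)cc1 | intermediate
8 | 2-[4-(2-hydroxyethyl)phenoxy]-4-{2-[3-(methoxymethoxy)phenyl]ethyl}phenyl formate | O=COc1ccc(CCc2cccc(OCOC)c2)cc1Oc1ccc(CCO)cc1 | intermediate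
9 | 2-[4-(2-hydroxyethyl)phenoxy]-4-{2-[3-(methoxymethoxy)phenyl]ethyl}phenol | Oc1ccc(CCc2cccc(OCOC)c2)cc1Oc1ccc(CCO)cc1 | intermediate
10 | 2-[4-(2-iodoethyl)phenoxy]-4-{2-[3-(methoxymethoxy)phenyl]ethyl}phenol | Oc1ccc(CCc2cccc(OCOC)c2)cc1Oc1ccc(CCI)cc1 | intermediate
11 | {2-[4-(2-iodoethyl)phenoxy]-4-{2-[3-(methoxymethoxy)phenyl]ethyl}phenoxy}triisopropylsilane | CC(C)[Si](Oc1ccc(CCc2cccc(OCOC)c2)cc1Oc1ccc(CCI)cc1)(C(C)C)C(C)C | intermediate
12 | diisopropyl squarate | CC(C)OC1=C(OC(C)C)C(=O)C1=O | starting material
13 | arylethyllithium: 2-(4-{5-[2-(3-(methoxymethoxy)phenyl)ethyl]-2-(triisopropylsilyloxy)phenoxy}phenyl)ethyllithium, from 11 by Li–I exchange | [Li]CCc1ccc(Oc2cc(CCc3cccc(OCOC)c3)ccc2O[Si](C(C)C)(C(C)C)C(C)C)cc1 | intermediate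
14 | lithium alkoxide of the 1,2-adduct (4-alkyl-4-lithiooxy-2,3-diisopropoxycyclobut-2-enone, racemic) | CC(C)OC1=C(OC(C)C)C(CCc2ccc(Oc3cc(CCc4cccc(OCOC)c4)ccc3O[Si](C(C)C)(C(C)C)C(C)C)cc2)(O[Li])C1=O | intermediate
15 | trifluoroacetate of the 1,2-adduct (racemic) | CC(C)OC1=C(OC(C)C)C(CCc2ccc(Oc3cc(CCc4cccc(OCOC)c4)ccc3O[Si](C(C)C)(C(C)C)C(C)C)cc2)(OC(=O)C(F)(F)F)C1=O | intermediate
16 | 3-isopropoxy-4-[2-(4-{5-[2-(3-(methoxymethoxy)phenyl)ethyl]-2-(triisopropylsilyloxy)phenoxy}phenyl)ethyl]cyclobut-3-ene-1,2-dione | CC(C)OC1=C(CCc2ccc(Oc3cc(CCc4cccc(OCOC)c4)ccc3O[Si](C(C)C)(C(C)C)C(C)C)cc2)C(=O)C1=O | intermediate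
17 | 3-hydroxy-4-[2-(4-{5-[2-(3-hydroxyphenyl)ethyl]-2-(triisopropylsilyloxy)phenoxy}phenyl)ethyl]cyclobut-3-ene-1,2-dione | OC1=C(CCc2ccc(Oc3cc(CCc4cccc(O)c4)ccc3O[Si](C(C)C)(C(C)C)C(C)C)cc2)C(=O)C1=O | intermediate
18 | chlorocyclobutenedione: 3-chloro-4-[2-(4-{5-[2-(3-hydroxyphenyl)ethyl]-2-(triisopropylsilyloxy)phenoxy}phenyl)ethyl]cyclobut-3-ene-1,2-dione | ClC1=C(CCc2ccc(Oc3cc(CCc4cccc(O)c4)ccc3O[Si](C(C)C)(C(C)C)C(C)C)cc2)C(=O)C1=O | intermediate
19 | macrocyclic cyclobutenedione, ring B OTIPS | O=C1C(=O)C2=C1CCc1ccc(cc1)Oc1cc(ccc1O[Si](C(C)C)(C(C)C)C(C)C)CCc1cccc(c1)O2 | intermediate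
20 | acetylene | C#C | starting material
21 | lithium acetylide | [Li]C#C | intermediate
22 | macrocyclic 4-ethynyl-4-hydroxycyclobut-2-enone, ring B OTIPS (racemic) | C#CC1(O)C(=O)C2=C1Oc1cccc(c1)CCc1ccc(O[Si](C(C)C)(C(C)C)C(C)C)c(c1)Oc1ccc(cc1)CC2 | intermediate
23 | macrocyclic (Z)-enynylketene, ring B OTIPS | C#C/C(O)=C1/Oc2cccc(c2)CCc2ccc(O[Si](C(C)C)(C(C)C)C(C)C)c(c2)Oc2ccc(cc2)CCC1=C=O | intermediate
24 | O-triisopropylsilyl-marchantinquinone | O=C1C=CC(=O)C2=C1CCc1ccc(cc1)Oc1cc(ccc1O[Si](C(C)C)(C(C)C)C(C)C)CCc1cccc(c1)O2 | intermediate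
25 | marchantinquinone (achiral) | O=C1C=CC(=O)C2=C1CCc1ccc(cc1)Oc1cc(ccc1O)CCc1cccc(c1)O2 | target

**Summary**
Total steps: 12. Longest linear sequence: 11 (steps 2–12, from 3 and 4).

**Steps most likely to fail**

1. **Step 9.** Intermolecular acylation (oligomerisation) or hydrolysis of the vinylogous acid chloride may outrun ring closure, in which case ring D would be grown first and the macrocycle closed on the quinone. The fallback sets out from 16. Lithium acetylide (THF, −78 °C) should give the racemic open-chain 4-ethynyl-4-hydroxy-3-isopropoxy-2-(2-arylethyl)cyclobut-2-enone F1, and heating in toluene should give the open-chain 2-isopropoxy-3-(2-arylethyl)-1,4-benzoquinone F2. Dilute H2SO4 in aqueous THF should then give the 2-hydroxyquinone with free ring C phenol F3, and oxalyl chloride/DMF should give the bench-stable 2-chloroquinone with free ring C phenol F4. Slow addition of F4 to Cs2CO3 in MeCN under high dilution would close the ring by addition–elimination of the phenoxide at C2 (haloquinone substitution) and come back to the route at 24.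

2. **Step 10.** Conjugate addition with loss of the aryloxide (opening of the macrocycle) or deprotonation of the C3–CH2 group may compete with 1,2-addition, so the two carbons would be introduced without a carbon nucleophile. The fallback sets out from 19. ClCo(PPh3)3 (benzene, rt) should insert into the C1–C4 bond to give the macrocyclic maleoylcobalt complex F5, a five-membered cobaltacycle with chloride and two phosphines on cobalt. Heating F5 under acetylene would give alkyne insertion and reductive elimination, coming back to the route at 24 and bypassing 22.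

3. **Step 11.** The diradical may be diverted by intermolecular hydrogen abstraction, five-membered closure or polymerisation, so a closed-shell ring expansion would be used instead. The fallback sets out from 19. Vinylmagnesium bromide (THF, −78 °C) should give the racemic macrocyclic 4-hydroxy-4-vinylcyclobut-2-enone F6. Heating in toluene (4π opening, 6π electrocyclisation of the dienylketene, tautomerisation) should give the ring B O-TIPS macrocyclic hydroquinone F7. Ag2O in Et2O would oxidise F7 while the ring B oxygen is still silylated, coming back to the route at 24.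

**Further compounds**
F1 | step 9 | 4-ethynyl-4-hydroxy-3-isopropoxy-2-(2-arylethyl)cyclobut-2-enone, open chain, ring C OMOM, ring B OTIPS (racemic) | C#CC1(O)C(OC(C)C)=C(CCc2ccc(Oc3cc(CCc4cccc(OCOC)c4)ccc3O[Si](C(C)C)(C(C)C)C(C)C)cc2)C1=O
F2 | step 9 | 2-isopropoxy-3-(2-arylethyl)-1,4-benzoquinone, open chain, ring C OMOM, ring B OTIPS | CC(C)OC1=C(CCc2ccc(Oc3cc(CCc4cccc(OCOC)c4)ccc3O[Si](C(C)C)(C(C)C)C(C)C)cc2)C(=O)C=CC1=O
F3 | step 9 | 2-hydroxy-3-(2-arylethyl)-1,4-benzoquinone with free ring C phenol, ring B OTIPS | OC1=C(CCc2ccc(Oc3cc(CCc4cccc(O)c4)ccc3O[Si](C(C)C)(C(C)C)C(C)C)cc2)C(=O)C=CC1=O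
F4 | step 9 | 2-chloro-3-(2-arylethyl)-1,4-benzoquinone with free ring C phenol, ring B OTIPS | ClC1=C(CCc2ccc(Oc3cc(CCc4cccc(O)c4)ccc3O[Si](C(C)C)(C(C)C)C(C)C)cc2)C(=O)C=CC1=O
F5 | step 10 | macrocyclic maleoylcobalt complex, chlorobis(triphenylphosphine)cobaltacyclopentenedione, ring B OTIPS | O=C1C2=C(CCc3ccc(cc3)Oc3cc(ccc3O[Si](C(C)C)(C(C)C)C(C)C)CCc3cccc(c3)O2)C(=O)[Co-2]1(Cl)([P+](c1ccccc1)(c1ccccc1)c1ccccc1)[P+](c1ccccc1)(c1ccccc1)c1ccccc1
F6 | step 11 | macrocyclic 4-hydroxy-4-vinylcyclobut-2-enone, ring B OTIPS (racemic) | C=CC1(O)C(=O)C2=C1Oc1cccc(c1)CCc1ccc(O[Si](C(C)C)(C(C)C)C(C)C)c(c1)Oc1ccc(cc1)CC2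
F7 | step 11 | macrocyclic hydroquinone, ring B OTIPS | Oc1ccc(O)c2c1CCc1ccc(cc1)Oc1cc(ccc1O[Si](C(C)C)(C(C)C)C(C)C)CCc1cccc(c1)O2
A1 | direct plan | 2-fluoro-3,6-dimethoxybenzaldehyde | COc1ccc(OC)c(C=O)c1F
A2 | direct plan | open dialdehyde, 2-(3-{2-[3-(4-formylphenoxy)-4-methoxyphenyl]ethyl}phenoxy)-3,6-dimethoxybenzaldehyde | COc1ccc(CCc2cccc(Oc3c(C=O)c(OC)ccc3OC)c2)cc1Oc1ccc(C=O)cc1
A3 | direct plan | macrocyclic stilbene trimethyl ether (E/Z mixture) | COc1ccc2cc1Oc1ccc(cc1)C=Cc1c(OC)ccc(OC)c1Oc1cccc(CC2)c1
A4 | direct plan | macrocyclic hydroquinone triol | Oc1ccc2cc1Oc1ccc(cc1)CCc1c(O)ccc(O)c1Oc1cccc(CC2)c1
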